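**Strategy**

Everything rests on cutting the bond from C2 of the 2,3-dihydrobenzofuran ring to the ipso carbon of the 4-hydroxyphenyl ring. C2 is an α-aryloxy carbon of the five-membered ring next to the C3 stereocentre, so it is made as a radical by decarboxylation: a nickel/photoredox decarboxylative arylation joins the complete dihydrobenzofuran-2-carboxylic acid to a 4-iodophenyl ether and sets C2 trans to the C3 aryl group from either C2 epimer. The precursor acid arises from a coumarin: rhodium-catalysed asymmetric 1,4-arylation fixes C3, and bromination with ring contraction converts the six-membered lactone into the dihydrofuran ring. Reduction, oxidation and debenzylation finish the route.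

Key step: step 5

Assumption (chemistry): Rh/SEGPHOS is taken to select the same coumarin face in 5 as in simple coumarins, where the (R)-ligand gives the (4R)-4-aryl lactone; (S)-SEGPHOS is therefore specified for (4S)-7, and the antipodal ligand would be used if the sense were reversed.

**Route**

Step 1
Reactants: 1 methyl 4-bromo-3,5-dihydroxybenzoate; 2 methyl acrylate
Product: 4 methyl 5-hydroxy-2-oxo-2H-chromene-7-carboxylate, via (E)-cinnamate diester 3 (not isolated)
Conditions: Pd(OAc)2, P(o-tol)3, Et3N, DMF, 100 °C; concentrate; then n-Bu3P (20 mol%), MeOH, 70 °C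
Reagents that add atoms: none
Why: The Heck reaction of the ester-activated aryl bromide with the acrylate should give the (E)-cinnamate, and reversible conjugate addition of the nucleophilic phosphine then allows E/Z isomerisation so that either of the two equivalent ortho hydroxyl groups closes the lactone with loss of methanol (Heck reaction followed by phosphine-catalysed isomerisation–lactonisation to the coumarin).

Step 2
Reactants: 4 methyl 5-hydroxy-2-oxo-2H-chromene-7-carboxylate
Product: 5 methyl 5-(benzyloxy)-2-oxo-2H-chromene-7-carboxylate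
Conditions: BnBr, K2CO3, DMF, rt
Reagents that add atoms: benzyl bromide, BrCc1ccccc1
Why: Williamson etherification of the only free phenol masks it for the enolate, carboxylate-oxidation and hydride steps that follow, and the coumarin lactone and the methyl ester are inert to carbonate in DMF.

Step 3
Reactants: 5 methyl 5-(benzyloxy)-2-oxo-2H-chromene-7-carboxylate; 6 [3,5-bis(benzyloxy)phenyl]boronic acid
Product: 7 methyl (4S)-5-(benzyloxy)-4-[3,5-bis(benzyloxy)phenyl]-2-oxo-3,4-dihydro-2H-chromene-7-carboxylate
Conditions: Rh(acac)(C2H4)2 (3 mol%), (S)-SEGPHOS, excess 6, dioxane/H2O 10:1, 60 °C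
Reagents that add atoms: none
Why: Hayashi–Miyaura rhodium-catalysed asymmetric 1,4-addition: the aryl–rhodium species inserts the C3=C4 double bond of the coumarin on the enantioface selected by the chiral bisphosphine, which sets C4 as S (the later C3 of the target), and water protonates the rhodium enolate, while esters and benzyl ethers are inert.

Step 4
Reactants: 7 methyl (4S)-5-(benzyloxy)-4-[3,5-bis(benzyloxy)phenyl]-2-oxo-3,4-dihydro-2H-chromene-7-carboxylate
Product: 9 (2S,3S)-4-(benzyloxy)-3-[3,5-bis(benzyloxy)phenyl]-6-(methoxycarbonyl)-2,3-dihydro-1-benzofuran-2-carboxylic acid, via trans-3-bromo lactone 8 (not isolated)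
Conditions: LiHMDS, THF, −78 °C; NBS (1.0 equiv); then LiOH, H2O, 0 °C to rt; aq. HCl to pH 3
Reagents that add atoms: N-bromosuccinimide, O=C1CCC(=O)N1Br (bromine of 8); lithium hydroxide, [Li+].[OH-] (carboxyl OH of 9)
Why: The lithium enolate of the lactone is brominated on the face opposite the C4 aryl group to give the trans α-bromo lactone, hydroxide then opens the aryl ester faster than it attacks the methyl benzoate, and the freed phenoxide displaces bromide in a 5-exo-tet SN2 reaction with inversion (ring contraction of a 3-halodihydrocoumarin to a 2,3-dihydrobenzofuran-2-carboxylic acid), the benzylic stereocentre being untouched and the C2 configuration being of no consequence for step 5.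

Step 5
Reactants: 9 (2S,3S)-4-(benzyloxy)-3-[3,5-bis(benzyloxy)phenyl]-6-(methoxycarbonyl)-2,3-dihydro-1-benzofuran-2-carboxylic acid; 10 1-(benzyloxy)-4-iodobenzene
Product: 11 methyl (2S,3S)-4-(benzyloxy)-2-[4-(benzyloxy)phenyl]-3-[3,5-bis(benzyloxy)phenyl]-2,3-dihydro-1-benzofuran-6-carboxylate
Conditions: Ir[dF(CF3)ppy]2(dtbbpy)PF6 (2 mol%), NiCl2·glyme (10 mol%), dtbbpy (15 mol%), Cs2CO3, DMF, blue LEDs, rt
Reagents that add atoms: none
Why: The caesium carboxylate of 9 is oxidised by the excited Ir(III) photocatalyst and loses CO2 to give the C2 α-aryloxy radical of the dihydrofuran ring, while Ni(0)/dtbbpy adds oxidatively into the C–I bond of 10; the radical is captured at nickel and reductive elimination from Ni(III)(aryl)(alkyl) forms the C2–C(ipso) bond, after which Ir(II) returns Ni(I) to Ni(0). This is the metallaphotoredox decarboxylative arylation known for α-oxy carboxylic acids with aryl halides. No ring is closed in this step. The new C2 stereocentre is set by substrate control: the planar C2 radical is bound and coupled on the ring face away from the C3 3,5-bis(benzyloxy)phenyl group, so the trans (2S,3S) isomer should result from either C2 epimer of 9, as in 1,2-trans-selective C-arylation of furanosyl radicals. The step needs cross-coupling to outrun β-hydride elimination or radical oxidation (both would aromatise to a 3-arylbenzofuran) and protodecarboxylation; fast C(sp3)–C(sp2) reductive elimination from Ni(III), the use of the aryl iodide rather than the bromide, and the absence of any other oxidisable carboxylate or free phenol secure this. C3 is not touched, because only the carboxyl-bearing carbon becomes a radical.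

Step 6
Reactants: 11 methyl (2S,3S)-4-(benzyloxy)-2-[4-(benzyloxy)phenyl]-3-[3,5-bis(benzyloxy)phenyl]-2,3-dihydro-1-benzofuran-6-carboxylate
Product: 12 {(2S,3S)-4-(benzyloxy)-2-[4-(benzyloxy)phenyl]-3-[3,5-bis(benzyloxy)phenyl]-2,3-dihydro-1-benzofuran-6-yl}methanol
Conditions: DIBAL-H (3 equiv), CH2Cl2, −78 to 0 °C; aq. Rochelle salt
Reagents that add atoms: none
Why: DIBAL-H reduces the methyl benzoate to the benzylic alcohol, while the benzyl ethers, the cyclic benzylic ether and both stereocentres are inert to the hydride at low temperature (ester reduction).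

Step 7
Reactants: 12 {(2S,3S)-4-(benzyloxy)-2-[4-(benzyloxy)phenyl]-3-[3,5-bis(benzyloxy)phenyl]-2,3-dihydro-1-benzofuran-6-yl}methanol
Product: 13 (2S,3S)-4-(benzyloxy)-2-[4-(benzyloxy)phenyl]-3-[3,5-bis(benzyloxy)phenyl]-2,3-dihydro-1-benzofuran-6-carbaldehyde
Conditions: activated MnO2 (excess), CH2Cl2, rt
Reagents that add atoms: none
Why: Activated manganese dioxide oxidises the benzylic alcohol selectively to the aryl aldehyde without over-oxidation and without touching the ethers or the stereocentres (benzylic oxidation).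

Step 8
Reactants: 13 (2S,3S)-4-(benzyloxy)-2-[4-(benzyloxy)phenyl]-3-[3,5-bis(benzyloxy)phenyl]-2,3-dihydro-1-benzofuran-6-carbaldehyde
Product: 14 (2S,3S)-3-(3,5-dihydroxyphenyl)-4-hydroxy-2-(4-hydroxyphenyl)-2,3-dihydro-1-benzofuran-6-carbaldehyde
Conditions: BCl3 (1 M in CH2Cl2), pentamethylbenzene, CH2Cl2, −78 °C; then H2O
Reagents that add atoms: none
Why: Boron trichloride cleaves the four aryl benzyl ethers at −78 °C while pentamethylbenzene traps the benzyl cations by Friedel–Crafts alkylation, a non-reductive debenzylation that leaves the aldehyde intact and, at this temperature, should leave the C2–O bond and the trans configuration of the dihydrofuran ring intact.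

**Compound list**

1 | methyl 4-bromo-3,5-dihydroxybenzoate | COC(=O)c1cc(O)c(Br)c(O)c1 | starting material
2 | methyl acrylate | C=CC(=O)OC | starting material
3 | methyl 3,5-dihydroxy-4-[(E)-3-methoxy-3-oxoprop-1-enyl]benzoate | COC(=O)/C=C/c1c(O)cc(cc1O)C(=O)OC | intermediate
4 | methyl 5-hydroxy-2-oxo-2H-chromene-7-carboxylate | COC(=O)c1cc(O)c2C=CC(=O)Oc2c1 | intermediate
5 | methyl 5-(benzyloxy)-2-oxo-2H-chromene-7-carboxylate | COC(=O)c1cc(OCc3ccccc3)c2C=CC(=O)Oc2c1 | intermediate
6 | [3,5-bis(benzyloxy)phenyl]boronic acid | OB(O)c1cc(OCc2ccccc2)cc(OCc2ccccc2)c1 | starting material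
7 | methyl (4S)-5-(benzyloxy)-4-[3,5-bis(benzyloxy)phenyl]-2-oxo-3,4-dihydro-2H-chromene-7-carboxylate | COC(=O)c1cc(OCc3ccccc3)c2c(c1)OC(=O)C[C@H]2c1cc(OCc2ccccc2)cc(OCc2ccccc2)c1 | intermediate
8 | methyl (3R,4S)-5-(benzyloxy)-4-[3,5-bis(benzyloxy)phenyl]-3-bromo-2-oxo-3,4-dihydro-2H-chromene-7-carboxylate (trans) | COC(=O)c1cc(OCc3ccccc3)c2c(c1)OC(=O)[C@H](Br)[C@H]2c1cc(OCc2ccccc2)cc(OCc2ccccc2)c1 | intermediate
9 | (2S,3S)-4-(benzyloxy)-3-[3,5-bis(benzyloxy)phenyl]-6-(methoxycarbonyl)-2,3-dihydro-1-benzofuran-2-carboxylic acid (trans) | COC(=O)c1cc(OCc3ccccc3)c2c(c1)O[C@H](C(=O)O)[C@H]2c1cc(OCc2ccccc2)cc(OCc2ccccc2)c1 | intermediate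
10 | 1-(benzyloxy)-4-iodobenzene | Ic1ccc(OCc2ccccc2)cc1 | starting material
11 | methyl (2S,3S)-4-(benzyloxy)-2-[4-(benzyloxy)phenyl]-3-[3,5-bis(benzyloxy)phenyl]-2,3-dihydro-1-benzofuran-6-carboxylate (trans) | COC(=O)c1cc(OCc3ccccc3)c2c(c1)O[C@H](c1ccc(OCc3ccccc3)cc1)[C@H]2c1cc(OCc2ccccc2)cc(OCc2ccccc2)c1 | intermediate
12 | {(2S,3S)-4-(benzyloxy)-2-[4-(benzyloxy)phenyl]-3-[3,5-bis(benzyloxy)phenyl]-2,3-dihydro-1-benzofuran-6-yl}methanol | OCc1cc(OCc3ccccc3)c2c(c1)O[C@H](c1ccc(OCc3ccccc3)cc1)[C@H]2c1cc(OCc2ccccc2)cc(OCc2ccccc2)c1 | intermediate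
13 | (2S,3S)-4-(benzyloxy)-2-[4-(benzyloxy)phenyl]-3-[3,5-bis(benzyloxy)phenyl]-2,3-dihydro-1-benzofuran-6-carbaldehyde | O=Cc1cc(OCc3ccccc3)c2c(c1)O[C@H](c1ccc(OCc3ccccc3)cc1)[C@H]2c1cc(OCc2ccccc2)cc(OCc2ccccc2)c1 | intermediate
14 | (2S,3S)-3-(3,5-dihydroxyphenyl)-4-hydroxy-2-(4-hydroxyphenyl)-2,3-dihydro-1-benzofuran-6-carbaldehyde (trans) | O=Cc1cc(O)c2c(c1)O[C@H](c1ccc(O)cc1)[C@H]2c1cc(O)cc(O)c1 | target

**Summary**

Total step count: 8. Longest linear sequence: 8 steps (1 to 14); 2, 6 and 10 are commercial coupling partners.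

**Steps most likely to fail**

Step 5. The alkyl–nickel intermediate may undergo β-hydride elimination, or the C2 radical may be oxidised further, either of which aromatises the ring to a 3-arylbenzofuran. Slow oxidative addition of the electron-rich aryl iodide may also let protodecarboxylation win, and the trans selectivity may be incomplete. The fallback sets out from 9 and comes back at 11. Acid 9 is esterified with N-hydroxyphthalimide (DIC, cat. DMAP, CH2Cl2) to the redox-active ester 6-methyl 2-(1,3-dioxoisoindolin-2-yl) (2S,3S)-4-(benzyloxy)-3-[3,5-bis(benzyloxy)phenyl]-2,3-dihydro-1-benzofuran-2,6-dicarboxylate F1. This is coupled under nickel catalysis without light (NiCl2·glyme, dtbbpy, THF/DMF, rt) with [4-(benzyloxy)phenyl]zinc chloride F2, prepared from commercial 1-(benzyloxy)-4-bromobenzene (Mg, LiCl; then ZnCl2). The radical then arises by reductive fragmentation of the ester and the aryl group arrives as a nucleophile, so no oxidative addition of an electron-rich aryl halide and no photo-oxidant are involved.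

Step 3. Insertion of the aryl–rhodium species may be slowed by the 5-benzyloxy group peri to C4, so that protodeboronation of 6 and hydrolysis of the lactone take over, and the facial selectivity may be lower than on simple coumarins. The fallback sets out from 5 and comes back at 7. Oxidative Heck arylation of 5 with 6 (Pd(OAc)2, 1,10-phenanthroline, O2, DMF, 80 °C) should give the flat 4-arylcoumarin methyl 5-(benzyloxy)-4-[3,5-bis(benzyloxy)phenyl]-2-oxo-2H-chromene-7-carboxylate F3. Copper hydride-catalysed asymmetric conjugate reduction (Cu(OAc)2, the DTBM-SEGPHOS antipode that gives 4S, (EtO)2MeSiH, t-BuOH, toluene) then gives 7. The stereocentre is thus set by delivery of the small hydride to C4, not by delivery of an aryl group.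

Step 8. The Lewis acid may ionise the benzylic C2–O bond of the dihydrofuran ring, which would open the ring, epimerise C2 or let the scavenger capture the cation; debenzylation may also stop short. The fallback sets out from 12 and comes back at 14. The benzyl ethers of alcohol 12 are removed by hydrogenolysis before the aldehyde exists (H2, Pd(OH)2/C, EtOAc/MeOH) to give the pentaol (2S,3S)-3-(3,5-dihydroxyphenyl)-6-(hydroxymethyl)-2-(4-hydroxyphenyl)-2,3-dihydro-1-benzofuran-4-ol F4. Its benzylic alcohol is then oxidised chemoselectively in the presence of the free phenols (activated MnO2, acetone, rt) to 14.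

Further compounds
F1 | step 5 | 6-methyl 2-(1,3-dioxoisoindolin-2-yl) (2S,3S)-4-(benzyloxy)-3-[3,5-bis(benzyloxy)phenyl]-2,3-dihydro-1-benzofuran-2,6-dicarboxylate | COC(=O)c1cc(OCc3ccccc3)c2c(c1)O[C@H](C(=O)ON1C(=O)c3ccccc3C1=O)[C@H]2c1cc(OCc2ccccc2)cc(OCc2ccccc2)c1
F2 | step 5 | [4-(benzyloxy)phenyl]zinc chloride | Cl[Zn]c1ccc(OCc2ccccc2)cc1
F3 | step 3 | methyl 5-(benzyloxy)-4-[3,5-bis(benzyloxy)phenyl]-2-oxo-2H-chromene-7-carboxylate | COC(=O)c1cc(OCc3ccccc3)c2c(c1)OC(=O)C=C2c1cc(OCc2ccccc2)cc(OCc2ccccc2)c1
F4 | step 8 | (2S,3S)-3-(3,5-dihydroxyphenyl)-6-(hydroxymethyl)-2-(4-hydroxyphenyl)-2,3-dihydro-1-benzofuran-4-ol | OCc1cc(O)c2c(c1)O[C@H](c1ccc(O)cc1)[C@H]2c1cc(O)cc(O)c1
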